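The constants were set for the occasion, and the outcome is calculated.

Every J charged stays counted as J, Q, Z or Z.D, and D enters the step from J to Q and the step from Q to Z at the same concentration.

    Z + D → Z.D (k1 = 0.630 M⁻¹ s⁻¹)
    Q + D → X + Z (k2 = 0.778 M⁻¹ s⁻¹)
    D ⇌ G (K3 = 1.2, k3 = 0.775 s⁻¹)
    J + D → X + Q (k4 = 2.21 M⁻¹ s⁻¹)

| flask | J | D | time |
|---|---|---|---|
| Saturday's | 0.10 M | 0.100 M | 25 s |
| Tuesday's | 0.10 M | 0.250 M | 25 s |
| Monday's | 0.10 M | 0.620 M | 25 s |

- which of these there is most of at the end, counted by the J in it, Saturday's (Q / Z / Z.D / J)
- which of these there is most of at the end, counted by the J in it, Tuesday's (Q / Z / Z.D / J)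
- which of these there is most of at the end, counted by the J in it, Monday's (Q / Z / Z.D / J)
- how much there is at the end of the one of these that leads, in percent of the J charged: Saturday's
- how much there is at the end of the one of these that leads, in percent of the J charged: Tuesday's
- how much there is at the end of the one of these that leads, in percent of the J charged: Monday's

Minutes. The first speaker held that D therefore cancels from the ratio of those two rates. She defined the crossing ratio, the rate constant of the J step over that of the Q step (their selectivity factor), as 2.84, and argued that Q rises while Q over J stands below it and falls once Q over J stands above it. From this she took a curve for Q, in shares of the J charged, against x, the share of J left, with r the inverse of the crossing ratio: Q = (x^r − x)/(1 − r). Its top lies at J 20.0% and Q 56.7%.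

I then reckoned the cost in D myself. Reaching that top takes one D for each J gone and one more for each J carried beyond Q, so at least 0.103 M. That is more than Saturday's 0.100 M and less than Tuesday's 0.250 M. I concluded that Saturday's must end below the crossing with Q still rising. That cost is less than the charges of D in Tuesday's and Monday's, but my reckoning went no further and named no leader for them.

The maker of the forecast put Q at 53% for Saturday's, Q at 42% for Tuesday's and Z.D at 80% for Monday's, reasoning that “Monday's has enough D to push most of the material through to Z.D”.

The run gives Q at 53.4% in Saturday's, Q at 42.0% in Tuesday's and Z.D at 79.9% in Monday's, the forecast's leaders. Saturday's ends with Q over J at 1.60, below the crossing ratio, and Tuesday's at 12.0, above it. A flask like Tuesday's holds the same Q and Z when charged with 0.830 times Tuesday's J. The neighbour of Tuesday's charged with 0.060 M of J ends with 1.26% of its J left, above the crossing at Q over J of 24.7. The curve gives Q 31.1% there, the run gives 31.1%, and Z leads that neighbour with 38.3%.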